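**Retrosynthetic overview**
- Last bond: ester C–O, by acylating only the primary hydroxyl of the triol enal with (11Z)-hexadec-11-enoic acid (from hex-1-yne, 1,6-dibromohexane and methyl 4-bromobutanoate).
- Key C–C bond (side-chain CH2–CH=): Pd-catalysed Negishi coupling of a ring-bound primary alkylzinc with an (E)-vinyl iodide.
- Vinyl iodide: new Ni-catalysed enantioselective reductive coupling of (3E)-4,8-dimethylnona-3,7-dienal with 1-(trimethylsilyl)propyne (sets the carbinol and the E-alkene), then iododesilylation.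
- Z-enal: ring ketone → ethynyl carbinol → iodo-Meyer–Schuster rearrangement → Pd-catalysed methylation.
- The only ring (the cyclohexane) is carried from phenol through its quinone monoketal; Cu-catalysed desymmetrising conjugate addition, enolate methylation/allylation and MeMgBr addition set the three ring stereocentres.

Assumption: the target is taken as drawn (ring CH R, tertiary carbinol S, quaternary carbon S, side-chain carbinol R, enal Z, side-chain alkenes E, ester alkene Z); a named ligand enantiomer is the one expected to give this sense, and its antipode is used if the observed sense is opposite. TBS = tert-butyldimethylsilyl (TBSO = its silyloxy group), TES = triethylsilyl.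

**Organozinc reagent**

Step 1
Reactants: 1 3-iodopropan-1-ol
Product: 2 tert-butyl(3-iodopropoxy)dimethylsilane
Conditions: TBSCl, imidazole, CH2Cl2, 0 °C to rt
Reagents that add atoms: tert-butyldimethylsilyl chloride, CC(C)(C)[Si](C)(C)Cl
Why: Standard silyl ether protection of a primary alcohol.

Step 2
Reactants: 2 tert-butyl(3-iodopropoxy)dimethylsilane
Product: 4 [3-(TBSO)propyl](trimethylsilylmethyl)zinc, via alkylzinc iodide 3 (not isolated)
Conditions: Zn dust (activated with BrCH2CH2Br and Me3SiCl), THF, 40 °C; then Me3SiCH2Li (pentane, 1.0 equiv), −78 to 0 °C; THF replaced by toluene and LiI filtered off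
Reagents that add atoms: zinc, [Zn]; (trimethylsilyl)methyllithium, C[Si](C)(C)C[Li]
Why: Direct zinc insertion into the primary C–I bond gives the alkylzinc iodide, and salt metathesis with Me3SiCH2Li gives a mixed diorganozinc whose trimethylsilylmethyl group is a non-transferable ligand, so the reagent has dialkylzinc reactivity but delivers only the functionalised alkyl group.

**Ring fragment**

Step 3
Reactants: 5 phenol
Product: 7 4,4-dimethoxycyclohexa-2,5-dien-1-one, via 4-methoxyphenol 6 (not isolated)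
Conditions: PhI(OAc)2 (2.1 equiv), MeOH, 0 °C to rt
Reagents that add atoms: methanol, CO
Why: Hypervalent-iodine oxidative dearomatisation; para-methoxylation and a second oxidation give the quinone monoketal.

Step 4
Reactants: 7 4,4-dimethoxycyclohexa-2,5-dien-1-one; 4 [3-(TBSO)propyl](trimethylsilylmethyl)zinc
Product: 9 (5S)-5-[3-(TBSO)propyl]-4,4-dimethoxycyclohex-2-en-1-one, via zinc dienolate 8 (not isolated)
Conditions: Cu(OTf)2 (2 mol%), (R,S,S)-phosphoramidite [(R)-BINOL-derived N,N-bis((S)-1-phenylethyl)phosphoramidite] (4 mol%), 4 (1.5 equiv), toluene, −25 °C; aq. NH4Cl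
Reagents that add atoms: none
Why: Copper-catalysed enantioselective conjugate addition of a diorganozinc desymmetrises the achiral dienone; only the functionalised alkyl group is transferred (Me3SiCH2 stays on zinc), and the chiral phosphoramidite selects one enantiotopic enone face and so sets C5 as S.

Step 5
Reactants: 9 (5S)-5-[3-(TBSO)propyl]-4,4-dimethoxycyclohex-2-en-1-one
Product: 11 (5S)-5-[3-(TBSO)propyl]-4,4-dimethoxy-6-methylcyclohex-2-en-1-one (both C6 epimers), via lithium dienolate 10 (not isolated)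
Conditions: LiN(iPr)2, THF, −78 °C; MeI, −78 to −20 °C
Reagents that add atoms: iodomethane, CI
Why: Kinetic α'-deprotonation (the γ-carbon is quaternary) and enolate C-methylation; the C6 configuration does not matter because step 6 erases it.

Step 6
Reactants: 11 (5S)-5-[3-(TBSO)propyl]-4,4-dimethoxy-6-methylcyclohex-2-en-1-one; 12 3-bromoprop-1-ene
Product: 14 (5S,6S)-6-allyl-5-[3-(TBSO)propyl]-4,4-dimethoxy-6-methylcyclohex-2-en-1-one, via lithium dienolate 13 (not isolated)
Conditions: LiN(iPr)2, THF, −78 to 0 °C; DMPU, 12, −78 to 0 °C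
Reagents that add atoms: none
Why: Enolate alkylation; allyl bromide attacks the tetrasubstituted enolate anti to the adjacent C5 side chain, creating the quaternary centre (6S) with allyl trans to that chain.

Step 7
Reactants: 14 (5S,6S)-6-allyl-5-[3-(TBSO)propyl]-4,4-dimethoxy-6-methylcyclohex-2-en-1-one
Product: 15 (2S,3S)-2-allyl-3-[3-(TBSO)propyl]-4,4-dimethoxy-2-methylcyclohexan-1-one
Conditions: [(Ph3P)CuH]6 (5 mol%), PPh3, H2 (10 bar), benzene, rt
Reagents that add atoms: none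
Why: Copper hydride conjugate reduction is selective for the enone C=C and leaves the isolated allyl group, ketal and silyl ether untouched.

Step 8
Reactants: 15 (2S,3S)-2-allyl-3-[3-(TBSO)propyl]-4,4-dimethoxy-2-methylcyclohexan-1-one
Product: 16 (1S,2S,3S)-2-allyl-3-[3-(TBSO)propyl]-4,4-dimethoxy-1,2-dimethylcyclohexan-1-ol
Conditions: MeMgBr, CeCl3, THF, −78 to 0 °C; aq. NH4Cl
Reagents that add atoms: methylmagnesium bromide, C[Mg]Br
Why: Organocerium-type 1,2-addition; in the chair with the C3 chain and allyl group equatorial the 2-methyl is axial, so the nucleophile adds axially from the face anti to it, giving the 1S carbinol with OH cis to the C3 chain.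

Step 9
Reactants: 16 (1S,2S,3S)-2-allyl-3-[3-(TBSO)propyl]-4,4-dimethoxy-1,2-dimethylcyclohexan-1-ol
Product: 17 (1S,2S,3S)-2-allyl-3-[3-(TBSO)propyl]-4,4-dimethoxy-1,2-dimethyl-1-(triethylsilyloxy)cyclohexane
Conditions: Et3SiOTf, 2,6-lutidine, CH2Cl2, −78 to 0 °C
Reagents that add atoms: triethylsilyl trifluoromethanesulfonate, CC[Si](CC)(CC)OS(=O)(=O)C(F)(F)F
Why: Silyl triflate silylation of the hindered tertiary alcohol (the ketal tolerates these conditions cold); it prevents later tetrahydrofuran formation by the alkoxide onto the 2-iodoethyl group.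

Step 10
Reactants: 17 (1S,2S,3S)-2-allyl-3-[3-(TBSO)propyl]-4,4-dimethoxy-1,2-dimethyl-1-(triethylsilyloxy)cyclohexane
Product: 19 (1S,2S,3S)-3-[3-(TBSO)propyl]-2-(2-hydroxyethyl)-4,4-dimethoxy-1,2-dimethyl-1-(triethylsilyloxy)cyclohexane, via ozonide 18 (not isolated)
Conditions: O3, CH2Cl2, −78 °C; then NaBH4, EtOH, −78 °C to rt
Reagents that add atoms: ozone, [O-][O+]=O
Why: Ozonolysis of the only C=C bond with reductive work-up shortens allyl to 2-hydroxyethyl.

Step 11
Reactants: 19 (1S,2S,3S)-3-[3-(TBSO)propyl]-2-(2-hydroxyethyl)-4,4-dimethoxy-1,2-dimethyl-1-(triethylsilyloxy)cyclohexane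
Product: 20 (1S,2S,3S)-3-[3-(TBSO)propyl]-2-(2-iodoethyl)-4,4-dimethoxy-1,2-dimethyl-1-(triethylsilyloxy)cyclohexane
Conditions: I2, PPh3, imidazole, CH2Cl2, 0 °C to rt
Reagents that add atoms: iodine, II
Why: Appel-type iodination of a primary alcohol by SN2 displacement.

Step 12
Reactants: 20 (1S,2S,3S)-3-[3-(TBSO)propyl]-2-(2-iodoethyl)-4,4-dimethoxy-1,2-dimethyl-1-(triethylsilyloxy)cyclohexane
Product: 21 (2S,3S,4S)-2-[3-(TBSO)propyl]-3-(2-iodoethyl)-3,4-dimethyl-4-(triethylsilyloxy)cyclohexan-1-one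
Conditions: PPTS (20 mol%), acetone/H2O 10:1, rt
Reagents that add atoms: water, O
Why: Mild acid hydrolysis of the dimethyl ketal; these conditions leave both silyl ethers in place and are too weak to epimerise C2.

Step 13
Reactants: 21 (2S,3S,4S)-2-[3-(TBSO)propyl]-3-(2-iodoethyl)-3,4-dimethyl-4-(triethylsilyloxy)cyclohexan-1-one
Product: 22 (2S,3S,4S)-1-ethynyl-2-[3-(TBSO)propyl]-3-(2-iodoethyl)-3,4-dimethyl-4-(triethylsilyloxy)cyclohexan-1-ol (both C1 epimers)
Conditions: HC≡CMgBr (3 equiv), CeCl3, THF, −78 to 0 °C; aq. NH4Cl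
Reagents that add atoms: ethynylmagnesium bromide, C#C[Mg]Br
Why: Cerium-moderated 1,2-addition of the small acetylide to the hindered ketone without enolisation; the new carbinol configuration is lost in step 14.

Step 14
Reactants: 22 (2S,3S,4S)-1-ethynyl-2-[3-(TBSO)propyl]-3-(2-iodoethyl)-3,4-dimethyl-4-(triethylsilyloxy)cyclohexan-1-ol
Product: 24 (2E)-2-iodo-2-[(2S,3S,4S)-2-[3-(TBSO)propyl]-3-(2-iodoethyl)-3,4-dimethyl-4-(triethylsilyloxy)cyclohexylidene]acetaldehyde, via allenol 23 (not isolated)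
Conditions: Ph3PAuNTf2 (2 mol%), MoO2(acac)2 (2 mol%), Ph3PO (5 mol%), N-iodosuccinimide (1.2 equiv), CH2Cl2, rt
Reagents that add atoms: N-iodosuccinimide, O=C1CCC(=O)N1I
Why: Gold/molybdenum co-catalysed Meyer–Schuster rearrangement with iodine trapping; the allenol is iodinated at its central carbon in the plane of the ring substituents from the less hindered ring-CH2 (C6) side, so iodine ends cis to C6 and CHO cis to the substituted C2.

Step 15
Reactants: 24 (2E)-2-iodo-2-[(2S,3S,4S)-2-[3-(TBSO)propyl]-3-(2-iodoethyl)-3,4-dimethyl-4-(triethylsilyloxy)cyclohexylidene]acetaldehyde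
Product: 25 (2Z)-2-[(2R,3S,4S)-2-[3-(TBSO)propyl]-3-(2-iodoethyl)-3,4-dimethyl-4-(triethylsilyloxy)cyclohexylidene]propanal
Conditions: MeZnCl (1.5 equiv), Pd(PPh3)4 (5 mol%), THF, 0 °C to rt
Reagents that add atoms: methylzinc chloride, C[Zn]Cl
Why: Negishi coupling of the α-iodoenal with retention of alkene geometry puts methyl where iodine was (now 2Z); the primary alkyl iodide is inert to zerovalent palladium here.

Step 16
Reactants: 25 (2Z)-2-[(2R,3S,4S)-2-[3-(TBSO)propyl]-3-(2-iodoethyl)-3,4-dimethyl-4-(triethylsilyloxy)cyclohexylidene]propanal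
Product: 26 tert-butyl{3-[(1R,2Z,5S,6S)-2-(1,1-dimethoxypropan-2-ylidene)-6-(2-iodoethyl)-5,6-dimethyl-5-(triethylsilyloxy)cyclohexyl]propoxy}dimethylsilane
Conditions: HC(OMe)3, CeCl3·7H2O (10 mol%), MeOH, rt
Reagents that add atoms: trimethyl orthoformate, COC(OC)OC
Why: Lewis-acid catalysed acetalisation masks the aldehyde for the organolithium step.

**Side-chain fragment**

Step 17
Reactants: 27 5-bromo-2-methylpent-2-ene
Product: 28 6-methylhept-5-en-1-yne
Conditions: LiC≡CH·H2NCH2CH2NH2, DMSO, 10 °C to rt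
Reagents that add atoms: lithium acetylide–ethylenediamine complex, [Li]C#C.NCCN
Why: SN2 alkylation of lithium acetylide by a primary bromide.

Step 18
Reactants: 28 6-methylhept-5-en-1-yne; 29 oxirane
Product: 32 (3E)-4,8-dimethylnona-3,7-dien-1-ol, via alkenylalane 30 (not isolated), via lithium alanate 31 (not isolated)
Conditions: Me3Al, Cp2ZrCl2 (20 mol%), CH2Cl2, rt; volatiles removed; n-BuLi, hexane/THF, −78 °C; 29, −78 °C to rt; aq. HCl
Reagents that add atoms: trimethylaluminium, C[Al](C)C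
Why: Zirconium-catalysed syn-carboalumination gives the E-alkenylalane regio- and stereoselectively, and its butyl ate complex opens oxirane with retention of alkene geometry.

Step 19
Reactants: 32 (3E)-4,8-dimethylnona-3,7-dien-1-ol
Product: 33 (3E)-4,8-dimethylnona-3,7-dienal
Conditions: Dess–Martin periodinane, NaHCO3, CH2Cl2, 0 °C; used at once
Reagents that add atoms: none
Why: Buffered Dess–Martin oxidation gives the β,γ-unsaturated aldehyde without double-bond migration.

Step 20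
Reactants: 33 (3E)-4,8-dimethylnona-3,7-dienal; 34 trimethyl(prop-1-yn-1-yl)silane
Product: 35 triethyl{[(1E,3R,5E)-2,6,10-trimethyl-1-(trimethylsilyl)undeca-1,5,9-trien-3-yl]oxy}silane
Conditions: Ni(cod)2 (10 mol%), preformed free chiral carbene [(4S,5S)-4,5-diphenyl-1,3-bis(2-methyl-6-(3,5-di-tert-butylphenyl)phenyl)imidazolidin-2-ylidene] (10 mol%), Et3SiH (2 equiv), THF, rt, slow addition of 33
Reagents that add atoms: triethylsilane, CC[SiH](CC)CC
Why: Proposed new method: zerovalent nickel carrying a bulky C2-symmetric chiral carbene should join 33 and 34 by oxidative cyclisation to an oxanickelacyclopentene in which the C–C bond forms at the methyl-bearing alkyne carbon (the silyl-bearing carbon prefers to bind nickel and the small methyl sits next to the new bond) while the ligand shields one aldehyde face to set 3R, after which σ-bond metathesis with Et3SiH and C–H reductive elimination deliver H syn to give the E-vinylsilane and the O-silyl ether directly; the closest known reaction type is the nickel-catalysed reductive coupling of aldehydes with aryl- or silyl-substituted alkynes (phosphine/Et3B or carbene/silane systems), which to my knowledge has not been shown with high enantioselectivity for 1-silylpropynes and linear, enolisable β,γ-unsaturated aldehydes.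

Step 21
Reactants: 35 triethyl{[(1E,3R,5E)-2,6,10-trimethyl-1-(trimethylsilyl)undeca-1,5,9-trien-3-yl]oxy}silane
Product: 36 triethyl{[(1E,3R,5E)-1-iodo-2,6,10-trimethylundeca-1,5,9-trien-3-yl]oxy}silane
Conditions: N-iodosuccinimide, 2,6-lutidine, (CF3)2CHOH, 0 °C, 10 min
Reagents that add atoms: N-iodosuccinimide, O=C1CCC(=O)N1I
Why: Ipso-iododesilylation of the vinylsilane (β-silyl cation stabilisation) proceeds with retention of geometry and faster than iodination of the remote trisubstituted alkenes.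

**Acid fragment**

Step 22
Reactants: 37 hex-1-yne; 38 1,6-dibromohexane
Product: 40 12-bromododec-5-yne, via hexynyllithium 39 (not isolated)
Conditions: n-BuLi, THF, −78 °C; 38 (3 equiv), DMPU, −78 °C to rt
Reagents that add atoms: none
Why: SN2 alkylation of a lithium acetylide; excess dibromide gives the mono-alkylated bromide.

Step 23
Reactants: 40 12-bromododec-5-yne; 41 methyl 4-bromobutanoate
Product: 43 methyl hexadec-11-ynoate, via Grignard reagent 42 (not isolated)
Conditions: Mg, THF, 40 °C; then 41, Li2CuCl4 (3 mol%), N-methylpyrrolidone, THF, 0 °C to rt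
Reagents that add atoms: none
Why: Copper-catalysed sp3–sp3 Grignard cross-coupling (Kochi type) tolerates the methyl ester at low temperature.

Step 24
Reactants: 43 methyl hexadec-11-ynoate
Product: 44 methyl (11Z)-hexadec-11-enoate
Conditions: H2 (1 atm), 5% Pd/CaCO3 poisoned with Pb(OAc)2, quinoline, hexane, rt
Reagents that add atoms: none
Why: Lindlar semihydrogenation; syn addition of H2 gives the Z-alkene.

Step 25
Reactants: 44 methyl (11Z)-hexadec-11-enoate
Product: 45 (11Z)-hexadec-11-enoic acid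
Conditions: LiOH, THF/H2O, rt; then aq. HCl
Reagents that add atoms: lithium hydroxide, [Li+].[OH-]
Why: Saponification of a methyl ester.

**Union and endgame**

Step 26
Reactants: 26 tert-butyl{3-[(1R,2Z,5S,6S)-2-(1,1-dimethoxypropan-2-ylidene)-6-(2-iodoethyl)-5,6-dimethyl-5-(triethylsilyloxy)cyclohexyl]propoxy}dimethylsilane; 36 triethyl{[(1E,3R,5E)-1-iodo-2,6,10-trimethylundeca-1,5,9-trien-3-yl]oxy}silane
Product: 48 tert-butyl{3-[(1R,2Z,5S,6S)-2-(1,1-dimethoxypropan-2-ylidene)-5,6-dimethyl-5-(triethylsilyloxy)-6-[(3E,5R,7E)-4,8,12-trimethyl-5-(triethylsilyloxy)trideca-3,7,11-trien-1-yl]cyclohexyl]propoxy}dimethylsilane, via alkyllithium 46 (not isolated), via alkylzinc chloride 47 (not isolated)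
Conditions: t-BuLi (2.1 equiv), Et2O, −78 °C; ZnCl2 (THF), −78 °C to rt; 36, Pd(dppf)Cl2 (5 mol%), THF, rt
Reagents that add atoms: none
Why: Negishi sp3–sp2 cross-coupling; iodine–lithium exchange, transmetalation to zinc and palladium-catalysed coupling with the vinyl iodide retain the E geometry and touch no stereocentre.

Step 27
Reactants: 48 protected coupling product
Product: 49 (2Z)-2-[(2R,3S,4S)-4-hydroxy-3-[(3E,5R,7E)-5-hydroxy-4,8,12-trimethyltrideca-3,7,11-trien-1-yl]-2-(3-hydroxypropyl)-3,4-dimethylcyclohexylidene]propanal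
Conditions: aq. HF (48%)/MeCN 1:19, 0 °C to rt
Reagents that add atoms: water, O
Why: Aqueous HF cleaves the three silyl ethers and hydrolyses the dimethyl acetal in one operation.

Step 28
Reactants: 49 triol enal; 45 (11Z)-hexadec-11-enoic acid
Product: 50 3-[(1R,2Z,5S,6S)-5-hydroxy-6-[(3E,5R,7E)-5-hydroxy-4,8,12-trimethyltrideca-3,7,11-trien-1-yl]-5,6-dimethyl-2-(1-oxopropan-2-ylidene)cyclohexyl]propyl (11Z)-hexadec-11-enoate
Conditions: EDC·HCl (1.1 equiv), DMAP (0.1 equiv), CH2Cl2, −20 to 0 °C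
Reagents that add atoms: none
Why: Carbodiimide (Steglich) esterification with one equivalent of acid at low temperature acylates the primary hydroxyl in preference to the secondary allylic and tertiary ones.

**Compound list**

1 | 3-iodopropan-1-ol | OCCCI | starting material
2 | tert-butyl(3-iodopropoxy)dimethylsilane | ICCCO[Si](C)(C)C(C)(C)C | intermediate
3 | [3-(TBSO)propyl]zinc iodide | I[Zn]CCCO[Si](C)(C)C(C)(C)C | intermediate (not isolated)
4 | [3-(TBSO)propyl](trimethylsilylmethyl)zinc | C[Si](C)(C)C[Zn]CCCO[Si](C)(C)C(C)(C)C | intermediate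
5 | phenol | Oc1ccccc1 | starting material
6 | 4-methoxyphenol | COc1ccc(O)cc1 | intermediate (not isolated)
7 | 4,4-dimethoxycyclohexa-2,5-dien-1-one | COC1(OC)C=CC(=O)C=C1 | intermediate
8 | (trimethylsilylmethyl)zinc (3S)-3-[3-(TBSO)propyl]-4,4-dimethoxycyclohexa-1,5-dien-1-olate | CC(C)(C)[Si](C)(C)OCCC[C@@H]1C(OC)(OC)C=CC(O[Zn]C[Si](C)(C)C)=C1 | intermediate (not isolated)
9 | (5S)-5-[3-(TBSO)propyl]-4,4-dimethoxycyclohex-2-en-1-one | CC(C)(C)[Si](C)(C)OCCC[C@@H]1C(OC)(OC)C=CC(=O)C1 | intermediate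
10 | lithium (3S)-3-[3-(TBSO)propyl]-4,4-dimethoxycyclohexa-1,5-dien-1-olate | CC(C)(C)[Si](C)(C)OCCC[C@@H]1C(OC)(OC)C=CC(O[Li])=C1 | intermediate (not isolated)
11 | (5S)-5-[3-(TBSO)propyl]-4,4-dimethoxy-6-methylcyclohex-2-en-1-one (C6 epimers) | CC(C)(C)[Si](C)(C)OCCC[C@@H]1C(OC)(OC)C=CC(=O)C1C | intermediate
12 | 3-bromoprop-1-ene | C=CCBr | starting material
13 | lithium (3S)-3-[3-(TBSO)propyl]-4,4-dimethoxy-2-methylcyclohexa-1,5-dien-1-olate | CC(C)(C)[Si](C)(C)OCCC[C@@H]1C(OC)(OC)C=CC(O[Li])=C1C | intermediate (not isolated)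
14 | (5S,6S)-6-allyl-5-[3-(TBSO)propyl]-4,4-dimethoxy-6-methylcyclohex-2-en-1-one | CC(C)(C)[Si](C)(C)OCCC[C@@H]1C(OC)(OC)C=CC(=O)[C@@]1(C)CC=C | intermediate
15 | (2S,3S)-2-allyl-3-[3-(TBSO)propyl]-4,4-dimethoxy-2-methylcyclohexan-1-one | CC(C)(C)[Si](C)(C)OCCC[C@@H]1C(OC)(OC)CCC(=O)[C@@]1(C)CC=C | intermediate
16 | (1S,2S,3S)-2-allyl-3-[3-(TBSO)propyl]-4,4-dimethoxy-1,2-dimethylcyclohexan-1-ol | CC(C)(C)[Si](C)(C)OCCC[C@@H]1C(OC)(OC)CC[C@](C)(O)[C@@]1(C)CC=C | intermediate
17 | (1S,2S,3S)-2-allyl-3-[3-(TBSO)propyl]-4,4-dimethoxy-1,2-dimethyl-1-(triethylsilyloxy)cyclohexane | CC(C)(C)[Si](C)(C)OCCC[C@@H]1C(OC)(OC)CC[C@](C)(O[Si](CC)(CC)CC)[C@@]1(C)CC=C | intermediate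
18 | ozonide of 17 (allyl CH=CH2 turned into a 1,2,4-trioxolan-3-yl group; ring stereocentres as in 17) | CC(C)(C)[Si](C)(C)OCCC[C@@H]1C(OC)(OC)CC[C@](C)(O[Si](CC)(CC)CC)[C@@]1(C)CC2OCOO2 | intermediate (not isolated)
19 | (1S,2S,3S)-3-[3-(TBSO)propyl]-2-(2-hydroxyethyl)-4,4-dimethoxy-1,2-dimethyl-1-(triethylsilyloxy)cyclohexane | CC(C)(C)[Si](C)(C)OCCC[C@@H]1C(OC)(OC)CC[C@](C)(O[Si](CC)(CC)CC)[C@@]1(C)CCO | intermediate
20 | (1S,2S,3S)-3-[3-(TBSO)propyl]-2-(2-iodoethyl)-4,4-dimethoxy-1,2-dimethyl-1-(triethylsilyloxy)cyclohexane | CC(C)(C)[Si](C)(C)OCCC[C@@H]1C(OC)(OC)CC[C@](C)(O[Si](CC)(CC)CC)[C@@]1(C)CCI | intermediate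
21 | (2S,3S,4S)-2-[3-(TBSO)propyl]-3-(2-iodoethyl)-3,4-dimethyl-4-(triethylsilyloxy)cyclohexan-1-one | CC(C)(C)[Si](C)(C)OCCC[C@@H]1C(=O)CC[C@](C)(O[Si](CC)(CC)CC)[C@@]1(C)CCI | intermediate
22 | (2S,3S,4S)-1-ethynyl-2-[3-(TBSO)propyl]-3-(2-iodoethyl)-3,4-dimethyl-4-(triethylsilyloxy)cyclohexan-1-ol (C1 epimers) | CC(C)(C)[Si](C)(C)OCCC[C@@H]1C(O)(C#C)CC[C@](C)(O[Si](CC)(CC)CC)[C@@]1(C)CCI | intermediate
23 | 2-[(2R,3S,4S)-2-[3-(TBSO)propyl]-3-(2-iodoethyl)-3,4-dimethyl-4-(triethylsilyloxy)cyclohexylidene]ethen-1-ol | CC(C)(C)[Si](C)(C)OCCC[C@@H]1C(=C=CO)CC[C@](C)(O[Si](CC)(CC)CC)[C@@]1(C)CCI | intermediate (not isolated)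
24 | (2E)-2-iodo-2-[(2S,3S,4S)-2-[3-(TBSO)propyl]-3-(2-iodoethyl)-3,4-dimethyl-4-(triethylsilyloxy)cyclohexylidene]acetaldehyde | CC(C)(C)[Si](C)(C)OCCC[C@@H]1/C(=C(/I)C=O)CC[C@](C)(O[Si](CC)(CC)CC)[C@@]1(C)CCI | intermediate
25 | (2Z)-2-[(2R,3S,4S)-2-[3-(TBSO)propyl]-3-(2-iodoethyl)-3,4-dimethyl-4-(triethylsilyloxy)cyclohexylidene]propanal | CC(C)(C)[Si](C)(C)OCCC[C@@H]1/C(=C(/C)C=O)CC[C@](C)(O[Si](CC)(CC)CC)[C@@]1(C)CCI | intermediate
26 | tert-butyl{3-[(1R,2Z,5S,6S)-2-(1,1-dimethoxypropan-2-ylidene)-6-(2-iodoethyl)-5,6-dimethyl-5-(triethylsilyloxy)cyclohexyl]propoxy}dimethylsilane | CC(C)(C)[Si](C)(C)OCCC[C@@H]1/C(=C(/C)C(OC)OC)CC[C@](C)(O[Si](CC)(CC)CC)[C@@]1(C)CCI | intermediate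
27 | 5-bromo-2-methylpent-2-ene | CC(C)=CCCBr | starting material
28 | 6-methylhept-5-en-1-yne | CC(C)=CCCC#C | intermediate
29 | oxirane | C1CO1 | starting material
30 | [(1E)-2,6-dimethylhepta-1,5-dien-1-yl]dimethylalane | C[Al](C)/C=C(\C)CCC=C(C)C | intermediate (not isolated)
31 | lithium butyl[(1E)-2,6-dimethylhepta-1,5-dien-1-yl]dimethylaluminate | [Li+].CCCC[Al-](C)(C)/C=C(\C)CCC=C(C)C | intermediate (not isolated)
32 | (3E)-4,8-dimethylnona-3,7-dien-1-ol | OCC/C=C(\C)CCC=C(C)C | intermediate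
33 | (3E)-4,8-dimethylnona-3,7-dienal | O=CC/C=C(\C)CCC=C(C)C | intermediate
34 | trimethyl(prop-1-yn-1-yl)silane | CC#C[Si](C)(C)C | starting material
35 | triethyl{[(1E,3R,5E)-2,6,10-trimethyl-1-(trimethylsilyl)undeca-1,5,9-trien-3-yl]oxy}silane | C[Si](C)(C)/C=C(\C)[C@H](O[Si](CC)(CC)CC)C/C=C(\C)CCC=C(C)C | intermediate
36 | triethyl{[(1E,3R,5E)-1-iodo-2,6,10-trimethylundeca-1,5,9-trien-3-yl]oxy}silane | I/C=C(\C)[C@H](O[Si](CC)(CC)CC)C/C=C(\C)CCC=C(C)C | intermediate
37 | hex-1-yne | CCCCC#C | starting material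
38 | 1,6-dibromohexane | BrCCCCCCBr | starting material
39 | hex-1-yn-1-yllithium | [Li]C#CCCCC | intermediate (not isolated)
40 | 12-bromododec-5-yne | CCCCC#CCCCCCCBr | intermediate
41 | methyl 4-bromobutanoate | COC(=O)CCCBr | starting material
42 | dodec-7-yn-1-ylmagnesium bromide | CCCCC#CCCCCCC[Mg]Br | intermediate (not isolated)
43 | methyl hexadec-11-ynoate | CCCCC#CCCCCCCCCCC(=O)OC | intermediate
44 | methyl (11Z)-hexadec-11-enoate | CCCC/C=C\CCCCCCCCCC(=O)OC | intermediate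
45 | (11Z)-hexadec-11-enoic acid | CCCC/C=C\CCCCCCCCCC(=O)O | intermediate
46 | alkyllithium from 26 (Li in place of I) | CC(C)(C)[Si](C)(C)OCCC[C@@H]1/C(=C(/C)C(OC)OC)CC[C@](C)(O[Si](CC)(CC)CC)[C@@]1(C)CC[Li] | intermediate (not isolated)
47 | alkylzinc chloride from 26 (ZnCl in place of I) | CC(C)(C)[Si](C)(C)OCCC[C@@H]1/C(=C(/C)C(OC)OC)CC[C@](C)(O[Si](CC)(CC)CC)[C@@]1(C)CC[Zn]Cl | intermediate (not isolated)
48 | tert-butyl{3-[(1R,2Z,5S,6S)-2-(1,1-dimethoxypropan-2-ylidene)-5,6-dimethyl-5-(triethylsilyloxy)-6-[(3E,5R,7E)-4,8,12-trimethyl-5-(triethylsilyloxy)trideca-3,7,11-trien-1-yl]cyclohexyl]propoxy}dimethylsilane | CC(C)(C)[Si](C)(C)OCCC[C@@H]1/C(=C(/C)C(OC)OC)CC[C@](C)(O[Si](CC)(CC)CC)[C@@]1(C)CC/C=C(\C)[C@H](O[Si](CC)(CC)CC)C/C=C(\C)CCC=C(C)C | intermediate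
49 | (2Z)-2-[(2R,3S,4S)-4-hydroxy-3-[(3E,5R,7E)-5-hydroxy-4,8,12-trimethyltrideca-3,7,11-trien-1-yl]-2-(3-hydroxypropyl)-3,4-dimethylcyclohexylidene]propanal | OCCC[C@@H]1/C(=C(/C)C=O)CC[C@](C)(O)[C@@]1(C)CC/C=C(\C)[C@H](O)C/C=C(\C)CCC=C(C)C | intermediate
50 | 3-[(1R,2Z,5S,6S)-5-hydroxy-6-[(3E,5R,7E)-5-hydroxy-4,8,12-trimethyltrideca-3,7,11-trien-1-yl]-5,6-dimethyl-2-(1-oxopropan-2-ylidene)cyclohexyl]propyl (11Z)-hexadec-11-enoate | CCCC/C=C\CCCCCCCCCC(=O)OCCC[C@@H]1/C(=C(/C)C=O)CC[C@](C)(O)[C@@]1(C)CC/C=C(\C)[C@H](O)C/C=C(\C)CCC=C(C)C | target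

**Step count**

Total steps: 28. Longest linear sequence: 18 (steps 1, 2, 4–16, 26–28).

**Three steps most likely to fail**

1. Step 20, the new nickel coupling. Regio- and enantiocontrol are unproven for this alkyne/aldehyde pair, and 33 is enolisable. The fallback uses known chemistry, sets out from 33 and comes back to the route at 36, so steps 20 and 21 are both bypassed. Addition of the zinc acetylide of trimethylsilylacetylene to 33 (Et2Zn, Ti(OiPr)4, the BINOL enantiomer that gives 3R, toluene/CH2Cl2) gives (3R,5E)-6,10-dimethyl-1-(trimethylsilyl)undeca-5,9-dien-1-yn-3-ol F1. K2CO3 in MeOH removes the silyl group to give (3R,5E)-6,10-dimethylundeca-5,9-dien-1-yn-3-ol F2. Zirconium-catalysed carboalumination (Me3Al, Cp2ZrCl2, CH2Cl2) followed by I2 gives (1E,3R,5E)-1-iodo-2,6,10-trimethylundeca-1,5,9-trien-3-ol F3, and Et3SiCl with imidazole converts it into 36.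

2. Step 14, the iodo-Meyer–Schuster rearrangement. The carbinol is very hindered and the alkene geometry rests on a steric argument. The fallback sets out from 21 and comes back at 25, bypassing steps 13–15. CH2=C(CH3)MgBr with CeCl3 adds to 21 to give (2S,3S,4S)-2-[3-(TBSO)propyl]-3-(2-iodoethyl)-3,4-dimethyl-1-(prop-1-en-2-yl)-4-(triethylsilyloxy)cyclohexan-1-ol F4 (both C1 epimers). Oxidative 1,3-transposition with pyridinium chlorochromate (C5H5NH[CrO3Cl], NaOAc, CH2Cl2; Babler–Dauben oxidation) gives 25 together with its 2E isomer, which is separated and re-equilibrated (cat. I2, light) for recycling.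

3. Step 8, the facial selectivity of the methyl addition that sets the tertiary carbinol. If the methyl group enters mainly from the wrong face, the fallback delivers oxygen instead of carbon to that face. It sets out from 15 and comes back at 16. Wittig methylenation (Ph3P=CH2 from Ph3PCH3Br and KOtBu, THF) gives tert-butyl{3-[(1S,2S)-2-allyl-6,6-dimethoxy-2-methyl-3-methylidenecyclohexyl]propoxy}dimethylsilane F5. m-CPBA (NaHCO3, CH2Cl2, −20 °C) epoxidises the more electron-rich 1,1-disubstituted alkene from its less hindered face to give tert-butyl{3-[(3S,4S,5S)-4-allyl-6,6-dimethoxy-4-methyl-1-oxaspiro[2.5]octan-5-yl]propoxy}dimethylsilane F6. LiEt3BH (THF, 0 °C) opens the epoxide at CH2 to give 16.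

**Further compounds**

F1 | step 20 | (3R,5E)-6,10-dimethyl-1-(trimethylsilyl)undeca-5,9-dien-1-yn-3-ol | C[Si](C)(C)C#C[C@H](O)C/C=C(\C)CCC=C(C)C
F2 | step 20 | (3R,5E)-6,10-dimethylundeca-5,9-dien-1-yn-3-ol | C#C[C@H](O)C/C=C(\C)CCC=C(C)C
F3 | step 20 | (1E,3R,5E)-1-iodo-2,6,10-trimethylundeca-1,5,9-trien-3-ol | I/C=C(\C)[C@H](O)C/C=C(\C)CCC=C(C)C
F4 | step 14 | (2S,3S,4S)-2-[3-(TBSO)propyl]-3-(2-iodoethyl)-3,4-dimethyl-1-(prop-1-en-2-yl)-4-(triethylsilyloxy)cyclohexan-1-ol | CC(C)(C)[Si](C)(C)OCCC[C@@H]1C(O)(C(C)=C)CC[C@](C)(O[Si](CC)(CC)CC)[C@@]1(C)CCI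
F5 | step 8 | tert-butyl{3-[(1S,2S)-2-allyl-6,6-dimethoxy-2-methyl-3-methylidenecyclohexyl]propoxy}dimethylsilane | CC(C)(C)[Si](C)(C)OCCC[C@@H]1C(OC)(OC)CCC(=C)[C@@]1(C)CC=C
F6 | step 8 | tert-butyl{3-[(3S,4S,5S)-4-allyl-6,6-dimethoxy-4-methyl-1-oxaspiro[2.5]octan-5-yl]propoxy}dimethylsilane | CC(C)(C)[Si](C)(C)OCCC[C@@H]1C(OC)(OC)CC[C@]3(OC3)[C@@]1(C)CC=C
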